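## The problem

The target is a 2,3-dihydro-1-benzofuran (benzene ring A fused to dihydrofuran ring B). It carries a 3-oxoprop-1-en-2-yl group on C2, a tiglate on C3, and a 1-(tigloyloxy)ethyl group on C5, para to the ring oxygen O1. C2 (R) and C3 (S) are adjacent and trans, so one can be set from the other through ring B. The side-chain carbinol carbon (R) lies across ring A, too far away to be controlled by them, and needs a reagent-controlled step of its own. Three groups rule out rough treatment. The C3 ester is benzylic and next to the C2 hydrogen, so acid or base can expel tiglic acid and aromatise ring B to a benzofuran. The side-chain ester is a secondary para-alkoxybenzylic ester that ionises easily in acid. The 2-substituted propenal is a Michael acceptor and makes the C2 hydrogen vinylogously acidic. The task is therefore to place O1, the branched three-carbon unit and the C3 oxygen on two neighbouring carbons, trans and in one absolute sense, and to bring in the aldehyde and the side-chain ester only at the end. The enabling feature is that C2 is bonded both to O1 and to the central carbon of the propen-2-yl unit, while C3 carries a trans oxygen. If O1 is moved from C2 onto that exocyclic carbon, the skeleton becomes a 2,2-dimethylchroman with trans oxygens on C3 and C4, which is what asymmetric epoxidation of a 2,2-dimethyl-2H-chromene followed by anti opening delivers.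

## Retrosynthesis

**14 to 12.** No skeletal bond is cut. The formyl oxygen is taken off, so that target 14 comes from the propen-2-yl compound 12 by allylic oxidation of the methyl group through alcohol 13. The propenal is the most fragile group of the molecule and should appear last. Carrying an oxygenated three-carbon unit through the route instead would need a protecting group and would change the key step. Compound 12 is much more robust. The forward reaction must choose the one electron-rich 1,1-disubstituted alkene over the two ester-deactivated tiglate alkenes and the methyl hydrogens over the C2 hydrogen, in a medium mild enough for two benzylic esters.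

**12 to 11 and 6, then 11 to 10.** The acyl–oxygen bond of the side-chain ester is cut to give carbinol 11 and tiglic acid 6. The carbinol C–H bond is then removed to give aryl methyl ketone 10. The remote stereocentre cannot be relayed from ring B, so a catalyst-controlled ketone reduction is the natural way to set it. Keeping the acetyl group until this late point also helps earlier steps. It is conjugated with O1 and damps ionisation at the benzylic oxygenated carbon, whereas the para-alkoxybenzylic carbinol it becomes would be a liability if carried further back. The forward steps must reduce one ketone without touching three alkenes and a benzylic ester, and must acylate the carbinol on oxygen without breaking its C–O bond.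

**10 to 7 (key disconnection).** The O1–C2 bond of 10 is cut and O1 is reattached to the central carbon of the propen-2-yl group, with a hydrogen returned to its CH2 terminus. This gives the six-membered chromanol 7, in which the old C2 is a carbinol carbon (C3 of the chroman) and the old C3 keeps its tiglate (C4 of the chroman). The alternative of closing ring B by a conventional O1–C2 substitution on an open chain would require a separate acyclic synthesis of two stereocentres. Here the isomeric skeleton is the direct product of chromene epoxidation and opening, and the tiglate already sits on the right oxygen. Compound 7 has no exocyclic alkene and its two stereocentres come from one catalytic step. The forward reaction must make the ring oxygen migrate from the CMe2 carbon to the activated carbinol carbon with inversion, in preference to participation of the neighbouring ester or migration of the aryl bond, and must end by loss of a methyl proton.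

**7 to 5 and 6.** The C4–O ester bond is cut to give epoxide 5 and tiglic acid 6. Opening the epoxide with the acid itself sets the trans relationship by inversion and places the acyl group on the benzylic oxygen in one operation. The route through a diol would need a regioselective acylation. The forward reaction must attack only the benzylic carbon, which the gem-dimethyl group next to C3 ensures, and must stay on the SN2 side.

**5 to 4.** The two C–O bonds of the oxirane are cut to give chromene 4, which has no stereocentre. Conjugated cis-alkenes of this type are the best substrates for manganese-salen epoxidation. One catalytic step must set both ring stereocentres in the (3R,4R) sense.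

**4 to 3, then 3 to 1 and 2.** The pyran ring is opened at the C4–C4a bond in the sense of a propargyl Claisen cascade to aryl propargyl ether 3. The ether C–O bond of 3 is then cut to phenol 1 and tertiary propargylic chloride 2. A direct one-step annulation through the ortho carbon of 1 would be shorter. However, the acetyl group makes that carbon a poor nucleophile, while the sigmatropic route does not depend on ring nucleophilicity and can give only one regioisomer, because both ortho positions of 1 are equivalent.

## Roads not taken

Alternative 1: The cut goes through three bonds of ring A (C3a–C7a, C4–C5, C6–C7), so rings A and B would be formed together by Cp*RuCl(cod)-catalysed [2+2+2] cyclotrimerisation of diyne A2 with the chiral alkyne A3 to give the silylated benzofuran A1. A2 is a silyl-capped ynol ether tethered through O1–C2–C3 to a terminal alkyne.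
- Merits: the route is convergent. The side-chain stereocentre is bought with A3. The allylic oxygen is already present as a silyl ether, so no late C–H oxidation is needed. No cation is generated next to an ester. In these respects it is better than the chosen plan.
- Weak points: A2 already contains the two contiguous stereocentres and a sensitive silyl ynol ether, so the stereochemical problem is only moved into an acyclic synthesis of several steps. The insertion regiochemistry (side chain at C5, not C6) depends on the trimethylsilyl group at C7, which must later be removed by protodesilylation next to acid-labile benzylic oxygens. Three silyl ethers on three different hydroxyl groups must then be converted into two tiglates and one aldehyde.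
- Comparison: the chosen plan offers eight steps from a simple phenol, no protecting groups, and two catalytic asymmetric reactions used on their best substrate classes.

Alternative 2: The cut removes C2–C3 and O1–C2, a [4+1] construction of ring B. The ylide from the chiral sulfonium salt A6 would add to the O-silylated salicylaldehyde A5 and close to the trans vinyl epoxide A7. One equivalent of Bu4NF would then free the phenoxide, which would open the allylic epoxide carbon in a 5-exo sense with inversion to give the trans hydroxy dihydrobenzofuran A4.
- Merits: ring B and both of its stereocentres arise in one pot. The C3 hydroxyl is free for direct esterification with 6. The allylic oxygen is in place. No carbocation is involved. This road could be about as short as the chosen one, and it avoids the main risk of the chosen key step.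
- Weak points: the trans/cis ratio and the facial selectivity of a 2-substituted, semi-stabilised allyl ylide towards an ortho-silyloxy benzaldehyde are not secured. The freed phenoxide is ortho to the benzylic epoxide carbon and can instead push out the benzylic C–O bond to an ortho-quinone methide, which would erase C3. SN2' opening is also possible. A5 needs its own synthesis, including the side-chain stereocentre. The end game must distinguish a primary allylic from a secondary benzylic silyl ether and oxidise the former alcohol while sparing an easily oxidised para-alkoxybenzylic one.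
- Comparison: in the chosen plan each stereocentre is set by a reaction type with close precedent on its substrate class, and the sensitive side-chain oxygen appears only two steps before the end.

Alternative 3: The cut is the C2–C3 bond alone. Enantioselective lithiation (t-BuLi, chiral bis(oxazoline)) of the benzylic CH2 of the eight-membered cyclic diether A9 would trigger a transannular [2,3]-Wittig shift. This forms C2–C3, releases the C=CH2 group and contracts the ring to the hydroxy dihydrobenzofuran A8.
- Merits: one step would create the C2–C3 bond, both stereocentres and the propen-2-yl group from an achiral ring. This is better bond-forming economy than any single step of the chosen plan.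
- Weak points: A8 is the 2,3-cis isomer (2R,3R). C3 would therefore have to be inverted, presumably by a Mitsunobu esterification with 6 at a benzylic carbinol that is prone to ionisation and to elimination to a benzofuran. A9 is a medium ring containing a Z aryl enol ether and has no simple synthesis. The ketone must be masked as a ketal because of t-BuLi, which costs two steps. The chiral ligand is stoichiometric. [1,2]-Shift and ring lithiation compete. The late allylic oxidation is still required.
- Comparison: the chosen plan gives the trans geometry directly from the epoxide stereochemistry, keeps the acetyl group unprotected, and uses catalytic asymmetric steps.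

Key step: step 5

Assumption: 3-chloro-3-methylbut-1-yne (2) is taken to be a commercially available starting material.

## Route

Step 1
Reactants: 1 4'-hydroxyacetophenone [1-(4-hydroxyphenyl)ethan-1-one]; 2 3-chloro-3-methylbut-1-yne
Product: 3 1-{4-[(2-methylbut-3-yn-2-yl)oxy]phenyl}ethan-1-one
Conditions: DBU (1.4 equiv), CuCl2·2H2O (0.1 mol %, divalent copper), MeCN, 0 °C → rt
Reagents that add atoms: none
Why: Copper-catalysed propargylic substitution (O-alkylation of a phenol by a tertiary propargylic chloride), in which copper activates the terminal alkyne so that chloride leaves under mild conditions and the phenoxide is captured on oxygen; the method is suited to acceptor-substituted phenols, and no stereocentre is formed.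

Step 2
Reactants: 3 1-{4-[(2-methylbut-3-yn-2-yl)oxy]phenyl}ethan-1-one
Product: 4 1-(2,2-dimethyl-2H-chromen-6-yl)ethan-1-one (6-acetyl-2,2-dimethyl-2H-chromene)
Conditions: N,N-diethylaniline, 190 °C
Reagents that add atoms: none
Why: Aromatic propargyl Claisen rearrangement followed by 1,5-hydrogen shift and oxa-6π electrocyclisation, the standard thermal route from aryl 1,1-dimethylpropargyl ethers to 2,2-dimethyl-2H-chromenes; the para position is occupied by the acetyl group and both ortho positions are equivalent, so only one chromene can form.

Step 3
Reactants: 4 1-(2,2-dimethyl-2H-chromen-6-yl)ethan-1-one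
Product: 5 (3R,4R)-6-acetyl-3,4-epoxy-2,2-dimethyl-3,4-dihydro-2H-chromene [1-((1aR,7bR)-2,2-dimethyl-1a,7b-dihydro-2H-oxireno[2,3-c]chromen-6-yl)ethan-1-one]
Conditions: (R,R)-N,N'-bis(3,5-di-tert-butylsalicylidene)-1,2-cyclohexanediaminomanganese chloride [(R,R)-(salen)MnCl, trivalent manganese] (3 mol %), 4-phenylpyridine N-oxide (0.2 equiv), aq NaOCl (pH 11.3, Na2HPO4), CH2Cl2, 0 °C
Reagents that add atoms: sodium hypochlorite, [Na+].[O-]Cl
Why: Jacobsen epoxidation, oxygen-atom transfer from the oxidised manganese salen complex to a cis-alkene conjugated with an arene, the substrate class (2,2-dimethylchromenes in particular) on which this catalyst is most selective; the (R,R) ligand directs the side-on approach of the alkene so that both new stereocentres are set as (3R,4R) by catalyst control, and the ketone is inert to buffered hypochlorite at 0 °C.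

Step 4
Reactants: 5 (3R,4R)-6-acetyl-3,4-epoxy-2,2-dimethyl-3,4-dihydro-2H-chromene; 6 tiglic acid [(2E)-2-methylbut-2-enoic acid]
Product: 7 (3R,4S)-6-acetyl-3-hydroxy-2,2-dimethyl-3,4-dihydro-2H-chromen-4-yl (2E)-2-methylbut-2-enoate
Conditions: tiglic acid (3 equiv), Cs2CO3 (10 mol %), DMF, 70 °C
Reagents that add atoms: none
Why: Carboxylate-promoted SN2 opening of an aryl epoxide by a carboxylic acid, in which the tiglate anion attacks benzylic C4 anti to the C–O bond while free acid hydrogen-bonds to the epoxide oxygen, C3 being shielded by the adjacent gem-dimethyl group; inversion at C4 gives the trans (3R,4S) hydroxy ester, the acetyl group para to O1 disfavours a benzylic cation that would leak to the cis isomer, and the excess of acid keeps the medium too weakly basic for the acyl group to move to the C3 hydroxyl.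

Step 5
Reactants: 7 (3R,4S)-6-acetyl-3-hydroxy-2,2-dimethyl-3,4-dihydro-2H-chromen-4-yl (2E)-2-methylbut-2-enoate
Product: 10 (2R,3S)-5-acetyl-2-(prop-1-en-2-yl)-2,3-dihydro-1-benzofuran-3-yl (2E)-2-methylbut-2-enoate, via C3 triflate 8 (not isolated), via bridged oxiranium triflate 9 (not isolated)
Conditions: Tf2O (1.2 equiv), 2,6-di-tert-butyl-4-methylpyridine (3 equiv), CH2Cl2, −78 °C → 0 °C
Reagents that add atoms: none
Why: Tf2O and the hindered pyridine convert the C3 hydroxyl of 7 into triflate 8; in the trans-diequatorial half-chair the C3–OTf bond is antiperiplanar to the O1–C2 ring bond, so a lone pair of O1 displaces triflate from the rear and gives the bridged oxiranium ion 9, which opens at its tertiary carbon as the base removes a methyl proton and leaves the propen-2-yl group. The closest known reaction type is the 1,2-aryloxy shift ring contraction of activated 3-hydroxy-2,2-dimethylchromans to 2-(propen-2-yl)-2,3-dihydrobenzofurans, which rests on the same stereoelectronic pattern as the ring contraction of pyranosides that carry an equatorial leaving group next to the ring oxygen; the 4-acyloxy group is an added substituent within that class. The dihydrofuran ring is closed by 3-exo-tet attack of O1 on C3 and becomes the five-membered ring when the old O1–CMe2 bond breaks. The new stereocentre, C2 of 10 (R), is set by substrate control, namely backside displacement at C3 of 7, whose configuration comes from the epoxide, while C4 of 7 becomes C3 of 10 untouched, so the trans chromanol gives the 2,3-trans product. The step needs aryloxy migration to win over tiglate participation, aryl shift and methyl or hydride shift: the diequatorial conformer places only ring bonds anti to the leaving group, the ester carbonyl can reach C3 only from the diaxial conformer, which sets the C4 ester against the axial C2 methyl group, and an acyloxy group stabilises the cation left by an aryl shift far less well than the tertiary centre left by the oxygen shift. Low temperature and a non-nucleophilic base keep the acetyl group from forming an enol triflate and the benzylic ester of 10 from eliminating.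

Step 6
Reactants: 10 (2R,3S)-5-acetyl-2-(prop-1-en-2-yl)-2,3-dihydro-1-benzofuran-3-yl (2E)-2-methylbut-2-enoate
Product: 11 (2R,3S)-5-[(1R)-1-hydroxyethyl]-2-(prop-1-en-2-yl)-2,3-dihydro-1-benzofuran-3-yl (2E)-2-methylbut-2-enoate
Conditions: RuCl[(R,R)-TsDPEN](p-cymene) (divalent ruthenium, 1 mol %), HCO2H/Et3N (5:2), EtOAc, 30 °C
Reagents that add atoms: none
Why: Noyori asymmetric transfer hydrogenation of an aryl methyl ketone, in which the metal hydride and the ligand N–H deliver hydride and proton together while the arene of the substrate lies against the p-cymene ligand, so the (R,R) catalyst gives the (R)-carbinol by catalyst control, independent of the distant ring stereocentres; formic acid makes the reduction irreversible, and this catalyst does not reduce the conjugated ester alkenes, the 1,1-disubstituted alkene or the benzylic ester.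

Step 7
Reactants: 11 (2R,3S)-5-[(1R)-1-hydroxyethyl]-2-(prop-1-en-2-yl)-2,3-dihydro-1-benzofuran-3-yl (2E)-2-methylbut-2-enoate; 6 tiglic acid
Product: 12 (2R,3S)-5-[(1R)-1-{[(2E)-2-methylbut-2-enoyl]oxy}ethyl]-2-(prop-1-en-2-yl)-2,3-dihydro-1-benzofuran-3-yl (2E)-2-methylbut-2-enoate
Conditions: tiglic acid (1.5 equiv), DCC (1.5 equiv), DMAP (0.2 equiv), CH2Cl2, 0 °C → rt
Reagents that add atoms: none
Why: Steglich esterification, carbodiimide activation of the acid with DMAP as acyl-transfer catalyst, acylates the carbinol on oxygen, so its C–O bond is not broken and the (R) configuration is kept; the neutral conditions suit the acid-labile para-alkoxybenzylic alcohol and the benzylic C3 ester, and the tiglate is the more stable alkene isomer, so its geometry is not at risk.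

Step 8
Reactants: 12 (2R,3S)-5-[(1R)-1-{[(2E)-2-methylbut-2-enoyl]oxy}ethyl]-2-(prop-1-en-2-yl)-2,3-dihydro-1-benzofuran-3-yl (2E)-2-methylbut-2-enoate
Product: 14 (2R,3S)-5-[(1R)-1-{[(2E)-2-methylbut-2-enoyl]oxy}ethyl]-2-(3-oxoprop-1-en-2-yl)-2,3-dihydro-1-benzofuran-3-yl (2E)-2-methylbut-2-enoate, via allylic alcohol 13 (not isolated)
Conditions: SeO2 (0.5 equiv), t-BuOOH (5.5 M in decane, 3 equiv), CH2Cl2, 0 °C → rt; filtration, then activated MnO2 (10 equiv), CH2Cl2, rt
Reagents that add atoms: selenium dioxide, O=[Se]=O (transfers the oxygen atom and is restored by tert-butyl hydroperoxide, CC(C)(C)OO)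
Why: Allylic oxidation with SeO2 and t-BuOOH (ene reaction at the terminal CH2 followed by [2,3]-sigmatropic shift) takes the methyl group of the 1,1-disubstituted alkene to the primary allylic alcohol 13 and partly further; this is the only electron-rich alkene, the two tiglate alkenes being deactivated by their ester groups, and the methyl hydrogens react in preference to the single hydrogen on the oxygen-bearing C2, as is established for propen-2-yl groups on dihydrobenzofurans. MnO2 then oxidises the remaining primary allylic alcohol 13 to the propenal without touching the esters, and no stereocentre is involved.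

## Compound list

1 | 4'-hydroxyacetophenone [1-(4-hydroxyphenyl)ethan-1-one] | CC(=O)c1ccc(O)cc1 | starting material
2 | 3-chloro-3-methylbut-1-yne | CC(C)(Cl)C#C | starting material
3 | 1-{4-[(2-methylbut-3-yn-2-yl)oxy]phenyl}ethan-1-one | CC(=O)c1ccc(OC(C)(C)C#C)cc1 | intermediate
4 | 1-(2,2-dimethyl-2H-chromen-6-yl)ethan-1-one | CC(=O)c1ccc2OC(C)(C)C=Cc2c1 | intermediate
5 | (3R,4R)-6-acetyl-3,4-epoxy-2,2-dimethyl-3,4-dihydro-2H-chromene | CC1(C)Oc2ccc(C(C)=O)cc2[C@H]2O[C@@H]12 | intermediate
6 | tiglic acid [(2E)-2-methylbut-2-enoic acid] | C/C=C(\C)C(=O)O | starting material
7 | (3R,4S)-6-acetyl-3-hydroxy-2,2-dimethyl-3,4-dihydro-2H-chromen-4-yl (2E)-2-methylbut-2-enoate | CC1(C)Oc2ccc(C(C)=O)cc2[C@H](OC(=O)/C(C)=C/C)[C@H]1O | intermediate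
8 | (3R,4S)-6-acetyl-2,2-dimethyl-3-[(trifluoromethanesulfonyl)oxy]-3,4-dihydro-2H-chromen-4-yl (2E)-2-methylbut-2-enoate (not isolated) | CC1(C)Oc2ccc(C(C)=O)cc2[C@H](OC(=O)/C(C)=C/C)[C@H]1OS(=O)(=O)C(F)(F)F | intermediate
9 | bridged oxiranium ion in which O1 is bonded to the aryl carbon, to the CMe2 carbon and to the inverted former C3, the former C4 keeping its tiglate; triflate salt (not isolated) | CC1(C)[O+]2c3ccc(C(C)=O)cc3[C@H](OC(=O)/C(C)=C/C)[C@@H]12.[O-]S(=O)(=O)C(F)(F)F | intermediate
10 | (2R,3S)-5-acetyl-2-(prop-1-en-2-yl)-2,3-dihydro-1-benzofuran-3-yl (2E)-2-methylbut-2-enoate | CC(=C)[C@H]1Oc2ccc(C(C)=O)cc2[C@@H]1OC(=O)/C(C)=C/C | intermediate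
11 | (2R,3S)-5-[(1R)-1-hydroxyethyl]-2-(prop-1-en-2-yl)-2,3-dihydro-1-benzofuran-3-yl (2E)-2-methylbut-2-enoate | CC(=C)[C@H]1Oc2ccc([C@@H](C)O)cc2[C@@H]1OC(=O)/C(C)=C/C | intermediate
12 | (2R,3S)-5-[(1R)-1-{[(2E)-2-methylbut-2-enoyl]oxy}ethyl]-2-(prop-1-en-2-yl)-2,3-dihydro-1-benzofuran-3-yl (2E)-2-methylbut-2-enoate | CC(=C)[C@H]1Oc2ccc([C@@H](C)OC(=O)/C(C)=C/C)cc2[C@@H]1OC(=O)/C(C)=C/C | intermediate
13 | (2R,3S)-2-(3-hydroxyprop-1-en-2-yl)-5-[(1R)-1-{[(2E)-2-methylbut-2-enoyl]oxy}ethyl]-2,3-dihydro-1-benzofuran-3-yl (2E)-2-methylbut-2-enoate (not isolated) | C=C(CO)[C@H]1Oc2ccc([C@@H](C)OC(=O)/C(C)=C/C)cc2[C@@H]1OC(=O)/C(C)=C/C | intermediate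
14 | (2R,3S)-5-[(1R)-1-{[(2E)-2-methylbut-2-enoyl]oxy}ethyl]-2-(3-oxoprop-1-en-2-yl)-2,3-dihydro-1-benzofuran-3-yl (2E)-2-methylbut-2-enoate | C=C(C=O)[C@H]1Oc2ccc([C@@H](C)OC(=O)/C(C)=C/C)cc2[C@@H]1OC(=O)/C(C)=C/C | target

## Step count and least certain steps

Total step count: 8. Longest linear sequence: 8 steps (1 to 14); tiglic acid 6 enters twice.

**Step 5 (key step).** The most likely failure is that ionisation of triflate 8 is diverted. The tiglate carbonyl can participate through the minor diaxial conformer, giving a dioxolanylium ion that would end as cis hydroxy esters, or the aryl bond can migrate. The aryl ether oxygen shares its lone pair with the para acetyl group and may be too slow to compete. Enol triflate formation at the acetyl group and loss of tiglic acid from 10 to a benzofuran are lesser concerns. The fallback keeps the disconnection but carries a non-participating acyl group through the shift and brings in the tiglate afterwards. It sets out from epoxide 5, which would be opened with dichloroacetic acid (catalytic cesium dichloroacetate, DMF) to (3R,4S)-6-acetyl-3-hydroxy-2,2-dimethyl-3,4-dihydro-2H-chromen-4-yl dichloroacetate F1. Tf2O and the hindered pyridine would convert this through (3R,4S)-6-acetyl-2,2-dimethyl-3-[(trifluoromethanesulfonyl)oxy]-3,4-dihydro-2H-chromen-4-yl dichloroacetate F2 into (2R,3S)-5-acetyl-2-(prop-1-en-2-yl)-2,3-dihydro-1-benzofuran-3-yl dichloroacetate F3. The electron-poor carbonyl oxygen is a much weaker neighbouring group, and the dichloroacetoxy group stabilises the cation of an aryl shift even less. Brief methanolysis (K2CO3, MeOH, 0 °C) would free 1-[(2R,3S)-3-hydroxy-2-(prop-1-en-2-yl)-2,3-dihydro-1-benzofuran-5-yl]ethan-1-one F4, and Steglich esterification with 6 would come back to the route at 10. The cost is two extra steps.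

**Step 4.** Two processes can go wrong: partial loss of stereospecificity through a benzylic cation, and migration of the tigloyl group from the C4 to the C3 oxygen while the alkoxide is exposed. The fallback separates opening from acylation. It sets out from 5, which would be hydrolysed under dilute acid (HClO4, THF/H2O, 0 °C) to 1-[(3R,4S)-3,4-dihydroxy-2,2-dimethyl-3,4-dihydro-2H-chromen-6-yl]ethan-1-one F5. One equivalent of 6 (DCC, DMAP, 0 °C) would then acylate the benzylic C4 hydroxyl in preference to the C3 hydroxyl, which is flanked by the quaternary carbon, and the sequence comes back at 7.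

**Step 8.** The oxidation can stall or lose selectivity, by attack on the allylic methyl groups of the tiglates or by acid-promoted ionisation of the para-alkoxybenzylic ester in the presence of selenous acid. The fallback replaces direct oxygen transfer by halogenation and substitution. It sets out from 12, which would undergo ene-type allylic chlorination (NaOCl, CeCl3·7H2O, CH2Cl2/H2O, 0 °C) to (2R,3S)-2-(3-chloroprop-1-en-2-yl)-5-[(1R)-1-{[(2E)-2-methylbut-2-enoyl]oxy}ethyl]-2,3-dihydro-1-benzofuran-3-yl (2E)-2-methylbut-2-enoate F6. Ganem oxidation of the allylic chloride with N-methylmorpholine N-oxide (NaI, MeCN, rt) would then come back at 14.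

**Step 6.** Hydrogen transfer to a para-alkoxy aryl ketone is slow, and long reaction times invite incomplete conversion and some loss of facial selectivity. The fallback changes from metal-catalysed hydrogen transfer to a CBS reduction: (S)-2-methyl-CBS-oxazaborolidine with catecholborane in toluene at −78 °C. Catecholborane is chosen because it does not hydroborate the 1,1-disubstituted alkene at that temperature. It sets out from 10 and comes back at 11 with no new compound.

## Further compounds

F1 | step 5 | (3R,4S)-6-acetyl-3-hydroxy-2,2-dimethyl-3,4-dihydro-2H-chromen-4-yl dichloroacetate | CC1(C)Oc2ccc(C(C)=O)cc2[C@H](OC(=O)C(Cl)Cl)[C@H]1O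
F2 | step 5 | (3R,4S)-6-acetyl-2,2-dimethyl-3-[(trifluoromethanesulfonyl)oxy]-3,4-dihydro-2H-chromen-4-yl dichloroacetate | CC1(C)Oc2ccc(C(C)=O)cc2[C@H](OC(=O)C(Cl)Cl)[C@H]1OS(=O)(=O)C(F)(F)F
F3 | step 5 | (2R,3S)-5-acetyl-2-(prop-1-en-2-yl)-2,3-dihydro-1-benzofuran-3-yl dichloroacetate | CC(=C)[C@H]1Oc2ccc(C(C)=O)cc2[C@@H]1OC(=O)C(Cl)Cl
F4 | step 5 | 1-[(2R,3S)-3-hydroxy-2-(prop-1-en-2-yl)-2,3-dihydro-1-benzofuran-5-yl]ethan-1-one | CC(=C)[C@H]1Oc2ccc(C(C)=O)cc2[C@@H]1O
F5 | step 4 | 1-[(3R,4S)-3,4-dihydroxy-2,2-dimethyl-3,4-dihydro-2H-chromen-6-yl]ethan-1-one | CC1(C)Oc2ccc(C(C)=O)cc2[C@H](O)[C@H]1O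
F6 | step 8 | (2R,3S)-2-(3-chloroprop-1-en-2-yl)-5-[(1R)-1-{[(2E)-2-methylbut-2-enoyl]oxy}ethyl]-2,3-dihydro-1-benzofuran-3-yl (2E)-2-methylbut-2-enoate | C=C(CCl)[C@H]1Oc2ccc([C@@H](C)OC(=O)/C(C)=C/C)cc2[C@@H]1OC(=O)/C(C)=C/C
F0 | step 6 | none | none
A1 | alternative 1 | (2R,3S)-3-(tert-butyldimethylsilyloxy)-2-[3-(tert-butyldimethylsilyloxy)prop-1-en-2-yl]-5-[(1R)-1-(tert-butyldimethylsilyloxy)ethyl]-7-(trimethylsilyl)-2,3-dihydro-1-benzofuran | C=C(CO[Si](C)(C)C(C)(C)C)[C@H]1Oc2c([Si](C)(C)C)cc([C@@H](C)O[Si](C)(C)C(C)(C)C)cc2[C@@H]1O[Si](C)(C)C(C)(C)C
A2 | alternative 1 | (3S,4R)-3-(tert-butyldimethylsilyloxy)-5-[(tert-butyldimethylsilyloxy)methyl]-4-{[(trimethylsilyl)ethynyl]oxy}hex-5-en-1-yne | C=C(CO[Si](C)(C)C(C)(C)C)[C@@H](OC#C[Si](C)(C)C)[C@@H](O[Si](C)(C)C(C)(C)C)C#C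
A3 | alternative 1 | (R)-(but-3-yn-2-yloxy)(tert-butyl)dimethylsilane | C#C[C@@H](C)O[Si](C)(C)C(C)(C)C
A4 | alternative 2 | (2R,3S)-2-[3-(tert-butyldimethylsilyloxy)prop-1-en-2-yl]-5-[(1R)-1-(tert-butyldimethylsilyloxy)ethyl]-2,3-dihydro-1-benzofuran-3-ol | C=C(CO[Si](C)(C)C(C)(C)C)[C@H]1Oc2ccc([C@@H](C)O[Si](C)(C)C(C)(C)C)cc2[C@@H]1O
A5 | alternative 2 | 2-(tert-butyldimethylsilyloxy)-5-[(1R)-1-(tert-butyldimethylsilyloxy)ethyl]benzaldehyde | O=Cc1cc([C@@H](C)O[Si](C)(C)C(C)(C)C)ccc1O[Si](C)(C)C(C)(C)C
A6 | alternative 2 | (1R,4R,5R)-6-{2-[(tert-butyldimethylsilyloxy)methyl]prop-2-en-1-yl}-4,7,7-trimethyl-6-thiabicyclo[3.2.1]octan-6-ium trifluoromethanesulfonate (S-allyl salt of isothiocineole; configuration at sulfur not drawn) | C[C@@H]1CC[C@@H]2C[C@H]1[S+](CC(=C)CO[Si](C)(C)C(C)(C)C)C2(C)C.[O-]S(=O)(=O)C(F)(F)F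
A7 | alternative 2 | (2S,3S)-2-{2-(tert-butyldimethylsilyloxy)-5-[(1R)-1-(tert-butyldimethylsilyloxy)ethyl]phenyl}-3-[3-(tert-butyldimethylsilyloxy)prop-1-en-2-yl]oxirane | C=C(CO[Si](C)(C)C(C)(C)C)[C@@H]1O[C@H]1c1cc([C@@H](C)O[Si](C)(C)C(C)(C)C)ccc1O[Si](C)(C)C(C)(C)C
A8 | alternative 3 | (2R,3R)-5-(2-methyl-1,3-dioxolan-2-yl)-2-(prop-1-en-2-yl)-2,3-dihydro-1-benzofuran-3-ol | CC(=C)[C@H]1Oc2ccc(C3(C)OCCO3)cc2[C@H]1O
A9 | alternative 3 | (4Z)-4-methyl-9-(2-methyl-1,3-dioxolan-2-yl)-1H,3H-2,6-benzodioxocine | C/C1=C/Oc2ccc(C3(C)OCCO3)cc2COC1
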